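The route rests on cutting ring C of the flavanone half at O1–C8a and C3–C4. O1–C2–C3 then becomes an enantiopure terminal aryl epoxide, and C4–C4a–C8a becomes a 2-fluoroaryl acyl-anion equivalent. In one operation the lithiated dithiane of 2-fluoro-4,6-dimethoxybenzaldehyde opens (R)-2-(3-bromo-4-methoxyphenyl)oxirane at CH2, and the released C2 alkoxide displaces fluoride at C8a, a formal [3+3] annulation. The step exploits two features: C8a of ring A lies meta to the C5 and C7 oxygens, so SNAr is not electronically blocked, and the C2–O1 bond is never broken. The spiro-dithiane then shields C2 from retro-oxa-Michael racemisation during the 3'–8'' Suzuki union with 8-iodo-tri-O-benzylapigenin. Unmasking and BCl3 deprotection finish the synthesis.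

Key step: step 5

Assumption: the target structure gives no descriptor for the 3'–8'' biaryl axis. The axis is therefore treated as configurationally labile at room temperature, and no axial control is attempted.

Step 1
Reactants: 1 1-fluoro-3,5-dimethoxybenzene
Product: 2 2-fluoro-4,6-dimethoxybenzaldehyde
Conditions: POCl3, DMF, 0 → 60 °C; then ice water
Reagents that add atoms: N,N-dimethylformamide, CN(C)C=O; water, O
Why: Vilsmeier–Haack formylation should take C2, which is activated ortho/para by both methoxy groups just as C4 is, but is flanked by the small fluorine rather than by two methoxy groups.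

Step 2
Reactants: 2 2-fluoro-4,6-dimethoxybenzaldehyde
Product: 3 2-(2-fluoro-4,6-dimethoxyphenyl)-1,3-dithiane
Conditions: HS(CH2)3SH, BF3·OEt2 (cat.), CH2Cl2, 0 °C → rt
Reagents that add atoms: propane-1,3-dithiol, SCCCS
Why: Lewis-acid-catalysed dithioacetalisation of an aromatic aldehyde is reliable and installs the Corey–Seebach acyl-anion mask without touching the aryl fluoride or the methyl ethers.

Step 3
Reactants: 4 2-bromoanisole
Product: 5 1-(3-bromo-4-methoxyphenyl)-2-chloroethan-1-one
Conditions: ClCH2COCl, AlCl3, CH2Cl2, 0 °C → rt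
Reagents that add atoms: chloroacetyl chloride, O=C(Cl)CCl
Why: Friedel–Crafts acylation should occur para to the methoxy group, the strongest director, with the ortho site next to it more hindered and the bromine only a weak director.

Step 4
Reactants: 5 1-(3-bromo-4-methoxyphenyl)-2-chloroethan-1-one
Product: 7 (R)-2-(3-bromo-4-methoxyphenyl)oxirane, via (R)-chlorohydrin 6 (not isolated)
Conditions: Cp*RhCl[(S,S)-TsDPEN] (0.2 mol%), HCO2H/Et3N 5:2, EtOAc, rt; then 2 M aq. NaOH, i-PrOH, 0 °C → rt
Reagents that add atoms: none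
Why: Noyori–Ikariya asymmetric transfer hydrogenation of the α-chloro aryl ketone sets the stereocentre, since the (S,S)-catalyst delivers hydride to the face that gives the (R)-chlorohydrin, and the following Williamson closure displaces chloride at CH2 without touching the carbinol C–O bond.

Step 5
Reactants: 3 2-(2-fluoro-4,6-dimethoxyphenyl)-1,3-dithiane; 7 (R)-2-(3-bromo-4-methoxyphenyl)oxirane
Product: 10 (2S)-2-(3-bromo-4-methoxyphenyl)-5,7-dimethoxyspiro[chromane-4,2'-[1,3]dithiane], via lithiodithiane 8 (not isolated), via lithium alkoxide 9 (not isolated)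
Conditions: 3 (1.1 equiv), n-BuLi (1.05 equiv), THF, −78 → −20 °C; 7 (1.0 equiv), −20 °C → rt; then KOt-Bu (1.1 equiv), DMPU, 60 °C
Reagents that add atoms: n-butyllithium, [Li]CCCC (the lithium of 8 and 9 only; nothing of it remains in 10)
Why: Corey–Seebach umpolung makes C4 a nucleophile, so the 2-aryl-2-lithio-1,3-dithiane 8 opens epoxide 7 by SN2 attack at its unsubstituted CH2, which forms C3–C4 and releases the C2 alkoxide 9. After the switch from lithium to potassium in THF/DMPU this alkoxide adds to the fluorine-bearing C8a of ring A and fluoride leaves from the Meisenheimer adduct (intramolecular SNAr etherification), which forms O1–C8a. Both events are known reaction types (dithiane–epoxide coupling and alkoxide–fluoroarene cyclisation to chromans) telescoped here into a formal [3+3] annulation, and the one ring closed, ring C, closes in a formally 6-exo-trig mode across C8a=C8 with help from the gem-dithio (Thorpe–Ingold) effect. No stereocentre is created: C2 is the epoxide carbon whose C–O bond is never broken, so the configuration of 7 is carried over with retention, and the descriptor changes from R to S only because the CIP ranks of aryl and CH2 swap. The step needs terminal rather than benzylic epoxide opening, secured by the bulk and softness of the tertiary carbanion, and substitution at C–F rather than C–OMe, secured because fluoride is the only competent nucleofuge while both methoxy groups sit meta to C8a and leave the charge-bearing carbons C4a, C6 and C8 unburdened. The aryl bromide is inert to the stabilised carbanion, and with C4 masked there is no carbonyl through which retro-aldol or E1cB loss of the alkoxide could scramble C2.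

Step 6
Reactants: 11 apigenin (5,7-dihydroxy-2-(4-hydroxyphenyl)-4H-chromen-4-one)
Product: 12 5,7-bis(benzyloxy)-2-(4-benzyloxyphenyl)-4H-chromen-4-one
Conditions: BnBr (4 equiv), K2CO3, DMF, 80 °C
Reagents that add atoms: benzyl bromide, BrCc1ccccc1
Why: Williamson etherification with excess benzyl bromide and heating should also alkylate the hydrogen-bonded C5 hydroxyl, giving a protecting-group set orthogonal to the methyl ethers that stay in the target.

Step 7
Reactants: 12 5,7-bis(benzyloxy)-2-(4-benzyloxyphenyl)-4H-chromen-4-one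
Product: 13 5,7-bis(benzyloxy)-2-(4-benzyloxyphenyl)-8-iodo-4H-chromen-4-one
Conditions: NIS (1.05 equiv), TFA (cat.), MeCN/CH2Cl2, 0 °C → rt, dark
Reagents that add atoms: N-iodosuccinimide, O=C1CCC(=O)N1I
Why: Electrophilic aromatic iodination should take the trioxygenated A ring of the flavone at C8, which is flanked by O1 and one benzyloxy group, whereas C6 is wedged between two benzyloxy groups.

Step 8
Reactants: 10 (2S)-2-(3-bromo-4-methoxyphenyl)-5,7-dimethoxyspiro[chromane-4,2'-[1,3]dithiane]; 13 5,7-bis(benzyloxy)-2-(4-benzyloxyphenyl)-8-iodo-4H-chromen-4-one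
Product: 15 (2S)-2-{3-[5,7-bis(benzyloxy)-2-(4-benzyloxyphenyl)-4-oxo-4H-chromen-8-yl]-4-methoxyphenyl}-5,7-dimethoxyspiro[chromane-4,2'-[1,3]dithiane], via pinacol boronate 14 (not isolated)
Conditions: 10, B2pin2 (1.05 equiv), KOAc, Pd(dppf)Cl2 (5 mol%), 1,4-dioxane, 90 °C; then 13, K3PO4, H2O, Pd(OAc)2/SPhos (5/10 mol%), 90 °C
Reagents that add atoms: bis(pinacolato)diboron, CC1(C)OB(OC1(C)C)B1OC(C)(C)C(C)(C)O1 (the boron and pinacol atoms of 14 only; nothing of it remains in 15)
Why: Miyaura borylation followed in the same flask by Suzuki–Miyaura coupling with a bulky biarylphosphine should forge the tri-ortho-substituted 3'–8'' bond, and the hot basic medium cannot racemise C2 because the C4 carbonyl is still a dithioketal.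

Step 9
Reactants: 15 the spiro-dithiane biaryl of step 8
Product: 16 5,7-bis(benzyloxy)-2-(4-benzyloxyphenyl)-8-{5-[(2S)-5,7-dimethoxy-4-oxochroman-2-yl]-2-methoxyphenyl}-4H-chromen-4-one
Conditions: MeI (excess), CaCO3, MeCN/THF/H2O, 45 °C
Reagents that add atoms: water, O
Why: In this alkylative dithiane hydrolysis S-methylation creates a leaving group, and the thionium ion, stabilised by electron-rich ring A, is trapped by water under CaCO3 buffering, a medium too mild to open ring C, so C2 keeps its configuration.

Step 10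
Reactants: 16 the tri-O-benzyl 5-O-methyl flavanone–flavone of step 9
Product: 17 8-{5-[(2S)-5-hydroxy-7-methoxy-4-oxochroman-2-yl]-2-methoxyphenyl}-5,7-dihydroxy-2-(4-hydroxyphenyl)-4H-chromen-4-one (the target)
Conditions: BCl3 (1 M in CH2Cl2, excess), C6HMe5, CH2Cl2, −78 → 0 °C; then MeOH, 1 M aq. HCl
Reagents that add atoms: none
Why: BCl3 cleaves aryl benzyl ethers at low temperature while pentamethylbenzene traps the benzyl cations, and among the methyl ethers it cleaves only the one at C5, whose oxygen forms a six-membered boron chelate with the C4 carbonyl (chelation-controlled dealkylation), in an acidic medium that avoids base-induced opening of ring C.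

Compound list
1 | 1-fluoro-3,5-dimethoxybenzene | COc1cc(F)cc(OC)c1 | starting material
2 | 2-fluoro-4,6-dimethoxybenzaldehyde | COc1cc(F)c(C=O)c(OC)c1 | intermediate
3 | 2-(2-fluoro-4,6-dimethoxyphenyl)-1,3-dithiane | COc1cc(F)c(C2SCCCS2)c(OC)c1 | intermediate
4 | 2-bromoanisole | COc1ccccc1Br | starting material
5 | 1-(3-bromo-4-methoxyphenyl)-2-chloroethan-1-one | COc1ccc(C(=O)CCl)cc1Br | intermediate
6 | (1R)-1-(3-bromo-4-methoxyphenyl)-2-chloroethan-1-ol | COc1ccc([C@@H](O)CCl)cc1Br | intermediate
7 | (R)-2-(3-bromo-4-methoxyphenyl)oxirane | COc1ccc([C@@H]2CO2)cc1Br | intermediate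
8 | 2-(2-fluoro-4,6-dimethoxyphenyl)-2-lithio-1,3-dithiane | [Li]C1(c2c(F)cc(OC)cc2OC)SCCCS1 | intermediate
9 | lithium (1S)-1-(3-bromo-4-methoxyphenyl)-2-[2-(2-fluoro-4,6-dimethoxyphenyl)-1,3-dithian-2-yl]ethan-1-olate | COc1cc(F)c(C2(C[C@H]([O-])c3ccc(OC)c(Br)c3)SCCCS2)c(OC)c1.[Li+] | intermediate
10 | (2S)-2-(3-bromo-4-methoxyphenyl)-5,7-dimethoxyspiro[chromane-4,2'-[1,3]dithiane] | COc1cc(OC)c2c(c1)O[C@H](c1ccc(OC)c(Br)c1)CC21SCCCS1 | intermediate
11 | apigenin | O=c1cc(-c2ccc(O)cc2)oc2cc(O)cc(O)c12 | starting material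
12 | 5,7-bis(benzyloxy)-2-(4-benzyloxyphenyl)-4H-chromen-4-one | O=c1cc(-c2ccc(OCc3ccccc3)cc2)oc2cc(OCc3ccccc3)cc(OCc3ccccc3)c12 | intermediate
13 | 5,7-bis(benzyloxy)-2-(4-benzyloxyphenyl)-8-iodo-4H-chromen-4-one | O=c1cc(-c2ccc(OCc3ccccc3)cc2)oc2c(I)c(OCc3ccccc3)cc(OCc3ccccc3)c12 | intermediate
14 | (2S)-5,7-dimethoxy-2-[4-methoxy-3-(4,4,5,5-tetramethyl-1,3,2-dioxaborolan-2-yl)phenyl]spiro[chromane-4,2'-[1,3]dithiane] | COc1cc(OC)c2c(c1)O[C@H](c1ccc(OC)c(B3OC(C)(C)C(C)(C)O3)c1)CC21SCCCS1 | intermediate
15 | (2S)-2-{3-[5,7-bis(benzyloxy)-2-(4-benzyloxyphenyl)-4-oxo-4H-chromen-8-yl]-4-methoxyphenyl}-5,7-dimethoxyspiro[chromane-4,2'-[1,3]dithiane] | COc1cc(OC)c2c(c1)O[C@H](c1ccc(OC)c(-c3c(OCc4ccccc4)cc(OCc4ccccc4)c4c(=O)cc(-c5ccc(OCc6ccccc6)cc5)oc34)c1)CC21SCCCS1 | intermediate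
16 | 5,7-bis(benzyloxy)-2-(4-benzyloxyphenyl)-8-{5-[(2S)-5,7-dimethoxy-4-oxochroman-2-yl]-2-methoxyphenyl}-4H-chromen-4-one | COc1cc(OC)c2c(c1)O[C@H](c1ccc(OC)c(-c3c(OCc4ccccc4)cc(OCc4ccccc4)c4c(=O)cc(-c5ccc(OCc6ccccc6)cc5)oc34)c1)CC2=O | intermediate
17 | 8-{5-[(2S)-5-hydroxy-7-methoxy-4-oxochroman-2-yl]-2-methoxyphenyl}-5,7-dihydroxy-2-(4-hydroxyphenyl)-4H-chromen-4-one | COc1cc(O)c2c(c1)O[C@H](c1ccc(OC)c(-c3c(O)cc(O)c4c(=O)cc(-c5ccc(O)cc5)oc34)c1)CC2=O | target

Total step count: 10 steps.
Longest linear sequence: 6 steps (1, 2, 5, 8, 9, 10, or equally 3, 4, 5, 8, 9, 10).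

Steps most likely to fail

Step 5. Several processes could interfere:
- ring lithiation next to fluorine in place of removal of the dithiane proton;
- benzylic opening or lithium-salt-induced rearrangement of the electron-rich epoxide;
- sluggish fluoride displacement;
- base-induced aryne formation at the bromide during the heating stage.

The fallback replaces the epoxide by a protected iodohydrin and makes the same two bonds in separate operations. It sets out from chlorohydrin 6, isolated by leaving out the NaOH stage of step 4, and from lithiodithiane 8, and it comes back at 10. Silylation (TBSCl, imidazole, DMF) should give the (R)-tert-butyldimethylsilyl ether of the chlorohydrin F1. Finkelstein exchange (NaI, 2-butanone, reflux) should then give the (R)-silyloxy iodide F2. Alkylation of 8 with F2 (THF/DMPU, −78 → 0 °C) should give the (S)-silyloxy fluoroaryl dithiane F3, and TBAF in THF should give the (S)-fluoroaryl alcohol F4. A separate SNAr closure (NaH, DMF, 60 °C) should then deliver 10.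

Step 8. Binding of the dithiane sulfur atoms to palladium, protodeboronation of the ortho-methoxy boronate and slow transmetalation at the doubly ortho-substituted iodide could stall the coupling. The fallback changes the organometallic partner and works without base or water. It sets out from 10 and comes back at 15. Bromine–lithium exchange (n-BuLi, THF, −78 °C) should give the aryllithium F5, and ZnCl2 should convert it into the arylzinc chloride F6. Negishi coupling of F6 with 13 (Pd2(dba)3/SPhos, THF, 50 °C) should give 15.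

Step 10. Three processes could erode the last step: loss of the non-chelated methyl ethers under excess BCl3, Friedel–Crafts re-benzylation of the electron-rich rings by released benzyl cations, and Lewis-acid-induced opening of ring C. The fallback separates the two tasks. It sets out from 16 and comes back at 17. Neutral hydrogenolysis (H2, Pd/C, EtOAc/MeOH, rt, on material freed from sulfur residues) should give the 5-O-methyl triphenol F7. A single chelation-directed demethylation at C5 (AlCl3, MeCN, rt, acidic work-up) should then give 17.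

Further compounds
F1 | step 5 | (R)-[1-(3-bromo-4-methoxyphenyl)-2-chloroethoxy](tert-butyl)dimethylsilane | COc1ccc([C@@H](O[Si](C)(C)C(C)(C)C)CCl)cc1Br
F2 | step 5 | (R)-[1-(3-bromo-4-methoxyphenyl)-2-iodoethoxy](tert-butyl)dimethylsilane | COc1ccc([C@@H](O[Si](C)(C)C(C)(C)C)CI)cc1Br
F3 | step 5 | (S)-{1-(3-bromo-4-methoxyphenyl)-2-[2-(2-fluoro-4,6-dimethoxyphenyl)-1,3-dithian-2-yl]ethoxy}(tert-butyl)dimethylsilane | COc1cc(F)c(C2(C[C@H](O[Si](C)(C)C(C)(C)C)c3ccc(OC)c(Br)c3)SCCCS2)c(OC)c1
F4 | step 5 | (1S)-1-(3-bromo-4-methoxyphenyl)-2-[2-(2-fluoro-4,6-dimethoxyphenyl)-1,3-dithian-2-yl]ethan-1-ol | COc1cc(F)c(C2(C[C@H](O)c3ccc(OC)c(Br)c3)SCCCS2)c(OC)c1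
F5 | step 8 | (2S)-2-(3-lithio-4-methoxyphenyl)-5,7-dimethoxyspiro[chromane-4,2'-[1,3]dithiane] | COc1cc(OC)c2c(c1)O[C@H](c1ccc(OC)c([Li])c1)CC21SCCCS1
F6 | step 8 | (2S)-2-[3-(chlorozincio)-4-methoxyphenyl]-5,7-dimethoxyspiro[chromane-4,2'-[1,3]dithiane] | COc1cc(OC)c2c(c1)O[C@H](c1ccc(OC)c([Zn]Cl)c1)CC21SCCCS1
F7 | step 10 | 8-{5-[(2S)-5,7-dimethoxy-4-oxochroman-2-yl]-2-methoxyphenyl}-5,7-dihydroxy-2-(4-hydroxyphenyl)-4H-chromen-4-one | COc1cc(OC)c2c(c1)O[C@H](c1ccc(OC)c(-c3c(O)cc(O)c4c(=O)cc(-c5ccc(O)cc5)oc34)c1)CC2=O
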